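Structural features

Sideritiflavone (14) is an achiral flavone: a benzene ring A is fused through the C4a–C8a bond to a 4-pyranone ring C, and a 3,4-dihydroxyphenyl ring B sits on C2. There is no stereocentre, so the task is one of regiochemistry on ring A, which carries no hydrogen at all: hydroxyl on C5, methoxyl on C6, C7 and C8, the ring oxygen on C8a and the C4 carbonyl on C4a. The C5 hydroxyl is held in a six-membered hydrogen bond to the C4 carbonyl, which makes it the least acidic and least nucleophilic phenol in the molecule. The fragile elements are the ring B catechol and any para-dihydroxy stage of ring A (both oxidise to quinones in air under base), and the pyranone C2, which hard nucleophiles can attack with ring opening. The real difficulty is to place four contiguous oxygens on a hexasubstituted ring and leave exactly one of them, that on C5, unmethylated. The key step uses the fact that C5–C6–C7–C8, with their four oxygens and the two inner methoxyls, are atom for atom dimethyl squarate, while C4a=C8a can be the C3=C2 double bond of a 2-aryl-4-pyranone that already holds rings C and B.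

Logic of the disconnections

14 to 13: the two O–CH2Ph bonds on ring B are cut. The catechol is the most oxidation-prone part of 14 and is best unmasked last. Benzyl ethers tolerate an organomagnesium reagent, DDQ, heat and carbonate base, and they leave without touching methyl ethers. The forward step must not reduce the C2=C3 bond of ring C.

13 to 12: the O–CH3 bond on the C8 oxygen is cut. The two hydroxyls of 12 differ sharply because only the C5 hydroxyl is chelated to the C4 carbonyl. The gain is that both hydroxyls can come from one ring-forming event. The demand is a single alkylation under mild base with exclusion of oxygen, since 12 is a hydroquinone.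

12 to 9 (through 11 and 10): the C8–C8a bond is cut and ring A is contracted to a four-membered ring by rejoining C5 to C8. This removes ring A with all four of its oxygens in one stroke and leaves a monocyclic pyranone bearing a squarate-derived carbinol. The hydroxyl of 9 is kept free on purpose: it is the donor that steers the ring opening, it becomes the C5 hydroxyl directly, and an alkyl group there would end on the wrong oxygen. The forward step demands outward rotation of that hydroxyl and a C–H carbon on the pyranone next to the point of attachment.

9 to 6 and 7 (through 8): the C4a–C5 bond is cut, that is, the bond from the pyranone carbon to the carbinol carbon. The carbinol carbon is a former carbonyl carbon of 7, so the polar addition of a pyranonyl metal is the natural forward reaction, and 7 is symmetric, so there is no site issue. The demand is that halogen–metal exchange outruns attack of the exchange reagent on the pyranone, that 8 survives long enough to add, and that it adds only once.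

6 to 5: no skeletal bond is cut; two hydrogens are returned to C2 and C3 (flavone numbering). Aromatising to the pyranone before metalation is a deliberate choice: 6 has no enolisable CH2 to quench 8, and the C–H carbon needed by the key step is in place. The forward dehydrogenation must spare the vinyl iodide and the benzyl ethers.

5 to 4: the C–I bond on the future C4a is cut. In 4 there is only one enone alpha carbon, so the position of the halogen is fixed by construction. Halogenating a finished 2-aryl-4-pyranone would instead have to choose between two alpha carbons.

4 to 1 and 2 (through 3): the O1–C8a and C2–C3 bonds (flavone numbering) are cut in a hetero-Diels–Alder sense. Both partners are commercial, and ring C with ring B attached arises in one operation. The stereocentre formed at C2 needs no control because it is removed two steps later.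

Other disconnections considered

Alternative 1: The cut is at the C6–O and C8–O bonds, going back to bromine on an intact flavone. Luteolin A1 would be protected on ring B as the diphenylmethylene ketal and brominated at both free ring A positions to give 6,8-dibromo-2-(2,2-diphenyl-1,3-benzodioxol-5-yl)-5,7-dihydroxychromen-4-one A2. The forward key step is a twofold Ullmann-type substitution with NaOMe and CuBr in DMF, which should give 2-(2,2-diphenyl-1,3-benzodioxol-5-yl)-5,7-dihydroxy-6,8-dimethoxychromen-4-one A3. Methylation of the C7 hydroxyl and removal of the ketal would finish the synthesis.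
- In its favour: the whole carbon skeleton is bought, no ring is built, and bromination can only go to C6 and C8. Ring opening and reclosure of ring C under the basic conditions would be degenerate, because ring A of A3 is symmetric. The route needs about five steps from A1 against seven here, and on step count it is the better plan.
- Against it: the substitution must occur twice on a doubly deprotonated, very electron-rich ring. Reductive loss of bromine and incomplete second substitution are the expected competitors, and hot methoxide also threatens the pyranone C2.
- Comparison: the final selective methylation rests on the same chelation argument as step 6 here, so the two plans are equal on that point. The alternative avoids the air-sensitive hydroquinone, which is a point for it. The chosen plan is preferred for mechanism: it sets the oxygen pattern by pericyclic steps with no redox side channel, and it does not depend on a natural product as raw material.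

Alternative 2: The cut is at C8–C7, C6–C5 and C5–C4a, a chromium carbene benzannulation (Dötz reaction). The carbene complex pentacarbonyl[{2-[3,4-bis(benzyloxy)phenyl]-3,4-dihydro-2H-pyran-6-yl}(methoxy)methylidene]chromium A4 would combine with dimethoxyethyne A5 and one carbonyl ligand to give racemic 3',4'-bis(benzyloxy)-5-hydroxy-6,7,8-trimethoxyflavan A6.
- In its favour: the carbene methoxyl becomes the C8 methoxyl and the inserted carbonyl becomes the free C5 hydroxyl. The annulation therefore delivers the exact methylation pattern of ring A with no selective alkylation and no hydroquinone, and on that point it is better than the chosen plan. A5 is symmetric, so alkyne regiochemistry does not arise, which is equal to the symmetric squarate here. The mechanism is closely related: a metal-bound vinylketene closes by the same six-electron cyclisation as 10.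
- Against it: A5 is a thermally labile, very electron-rich alkyne, and such alkynes tend to give insertion products other than the phenol. Chromium is used stoichiometrically. Ring C of A6 is at the wrong oxidation level: C4 must become a carbonyl and C2–C3 a double bond in the presence of a para-methoxyphenol ring A that is itself easily oxidised. At least three further steps and a phenol protection would be needed, and a stereocentre is made at C2 only to be destroyed.
- Comparison: better than the chosen plan on the methylation pattern, weaker on reagent handling, on the oxidation state of ring C and on step count.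

Alternative 3: The cut is at C4a–C8a and O1–C2, a biomimetic folding. The precursor methyl 4-{6-[3,4-bis(benzyloxy)phenyl]-4-oxo-4H-pyran-2-yl}-2,4-dimethoxy-3-oxobutanoate A7 would be opened by Mg(OMe)2 in methanol to a magnesium-chelated tricarbonyl array. The carbon that becomes C4a, now flanked by two carbonyls, would acylate itself with the terminal ester (Claisen-type closure of ring A). On acidification a phenol oxygen would add to the aroyl carbon C2 with loss of water, giving 3',4'-bis(benzyloxy)-5,7-dihydroxy-6,8-dimethoxyflavone A8.
- In its favour: two rings form in one operation without a transition metal. The phloroglucinol stage is symmetric, so either ortho phenol closes to the same flavone, and no hydroquinone appears, which is a point for it.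
- Against it: A7 is hardly simpler than the target. Its chain with two methoxylated methines between carbonyls needs several Claisen-type acylations of alpha-methoxy esters, each giving an unsymmetrical polycarbonyl prone to cleavage. The chain can also fold in other ways, by oxygen acylation to a 2-pyranone or by aldol closure.
- Comparison: A8 still needs methylation at C7 and hydrogenolysis, the same two closing steps as the chosen plan, so the end-games are equal. The chosen plan is preferred on structure, because ring A comes from a four-carbon unit that is commercial and symmetric, and on step count, because A7 would take more steps to assemble than 9.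

Key step: step 5

Assumption: 3, 4, 5, 9 and 11 are racemates (3 as a mixture of diastereomers); every one of their stereocentres is erased before 12, so no asymmetric induction is planned.

Step 1
Reactants: 1 3,4-bis(benzyloxy)benzaldehyde; 2 (E)-1-methoxy-3-(trimethylsilyloxy)buta-1,3-diene
Product: 4 rac-2-[3,4-bis(benzyloxy)phenyl]-2,3-dihydro-4H-pyran-4-one, via silyloxy dihydropyran cycloadduct 3 (not isolated)
Conditions: ZnCl2 (10 mol%), THF, rt; then TFA, CH2Cl2, 0 °C
Reagents that add atoms: none
Why: Lewis-acid-catalysed hetero-Diels–Alder reaction of an aromatic aldehyde with an electron-rich 1-alkoxy-3-silyloxydiene; acid then hydrolyses the silyl enol ether of 3 and eliminates methanol to give the vinylogous ester 4. The C2 stereocentre forms as a racemate and is left uncontrolled because step 3 removes it.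

Step 2
Reactants: 4 rac-2-[3,4-bis(benzyloxy)phenyl]-2,3-dihydro-4H-pyran-4-one
Product: 5 rac-2-[3,4-bis(benzyloxy)phenyl]-5-iodo-2,3-dihydro-4H-pyran-4-one
Conditions: I2, pyridine, CH2Cl2, 0 °C to rt, dark
Reagents that add atoms: iodine, II
Why: Electrophilic alpha-iodination of a beta-alkoxy enone with iodine and pyridine; C5 is the only nucleophilic enone alpha carbon of 4, so the iodine position is fixed by the substrate. The benzyloxy arene should not be iodinated by I2 without acid or oxidant.

Step 3
Reactants: 5 rac-2-[3,4-bis(benzyloxy)phenyl]-5-iodo-2,3-dihydro-4H-pyran-4-one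
Product: 6 2-[3,4-bis(benzyloxy)phenyl]-5-iodo-4H-pyran-4-one
Conditions: DDQ, 1,4-dioxane (dry), 100 °C
Reagents that add atoms: none
Why: DDQ dehydrogenation of the flavanone-to-flavone type: hydride abstraction from C2–H, which is benzylic, alpha to the ring oxygen and para to a benzyloxy donor, then loss of a C3 proton gives the cross-conjugated 4-pyranone. Aryl benzyl ethers and the vinyl iodide should be inert to DDQ when water is excluded.

Step 4
Reactants: 6 2-[3,4-bis(benzyloxy)phenyl]-5-iodo-4H-pyran-4-one; 7 dimethyl squarate (3,4-dimethoxycyclobut-3-ene-1,2-dione)
Product: 9 rac-4-{6-[3,4-bis(benzyloxy)phenyl]-4-oxo-4H-pyran-3-yl}-4-hydroxy-2,3-dimethoxycyclobut-2-en-1-one, via pyranonylmagnesium chloride 8 (not isolated)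
Conditions: iPrMgCl·LiCl (1.05 equiv), THF, −78 °C, 20 min; then add to 7 (1.5 equiv), THF, −78 °C; sat. aq. NH4Cl
Reagents that add atoms: none
Why: Iodine–magnesium exchange of a cyclic alpha-iodo-beta-alkoxy enone is fast at low temperature because the sp2 carbanion is stabilised by the adjacent carbonyl and ring oxygen, and 6 has no enolisable hydrogen to quench it. The alkenylmagnesium 8 then adds 1,2 to one of the two equivalent strained carbonyls of 7, with inverse addition and excess 7 to prevent a second addition. The new carbinol centre is racemic and is lost in step 5.

Step 5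
Reactants: 9 rac-4-{6-[3,4-bis(benzyloxy)phenyl]-4-oxo-4H-pyran-3-yl}-4-hydroxy-2,3-dimethoxycyclobut-2-en-1-one
Product: 12 3',4'-bis(benzyloxy)-5,8-dihydroxy-6,7-dimethoxyflavone, via dienylketene 10 (not isolated), via cyclohexadienone tautomer 11 (not isolated)
Conditions: toluene (degassed), 110 °C, Ar, dark; crude product kept under Ar
Reagents that add atoms: none
Why: Moore cyclization, the thermal ring expansion of 4-alkenyl- and 4-aryl-4-hydroxycyclobutenones, here with the C2=C3 bond of the pyranone as the unsaturated arm. Heating cleaves the C1–C4 bond of the cyclobutenone by conrotatory four-electron ring opening; the hydroxyl, the strongest donor on the carbinol carbon, rotates outward, which turns the pyranonyl group inward and gives the (Z)-dienylketene 10. The ketene carbon and the pyranone C–H carbon next to the ring oxygen are then the ends of a triene, and thermal disrotatory six-electron electrocyclisation forms C8–C8a and closes the six-membered carbocyclic ring A as dienone 11. Enolisation moves the C8a hydrogen to the C8 oxygen and aromatises ring A to hydroquinone 12, driven by aromaticity and the new hydrogen bond from the C5 hydroxyl to the C4 carbonyl. No stereocentre survives: the carbinol centre of 9 becomes sp2 in 10, and the transient C8a centre of 11 is erased by tautomerisation. The step needs torquoselectivity, since inward rotation of the hydroxyl would lead to lactonisation to a furanone, and the donor hydroxyl secures it. Site selectivity is structural: the other neighbour of the attachment carbon is the C4 carbonyl carbon, which cannot take part. Oxygen is excluded because 12 is a hydroquinone.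

Step 6
Reactants: 12 3',4'-bis(benzyloxy)-5,8-dihydroxy-6,7-dimethoxyflavone
Product: 13 3',4'-bis(benzyloxy)-5-hydroxy-6,7,8-trimethoxyflavone
Conditions: MeI (1.1 equiv), K2CO3 (1.1 equiv), acetone (degassed), rt, Ar
Reagents that add atoms: iodomethane, CI
Why: Williamson ether synthesis with one equivalent of base and alkylating agent; the C8 phenol is the more acidic and far more nucleophilic one because the C5 hydroxyl is tied up in the hydrogen bond to the C4 carbonyl, the classical basis for partial methylation of 5-hydroxyflavones. Exclusion of air should prevent oxidation of the phenoxide to the quinone.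

Step 7
Reactants: 13 3',4'-bis(benzyloxy)-5-hydroxy-6,7,8-trimethoxyflavone
Product: 14 sideritiflavone (3',4',5-trihydroxy-6,7,8-trimethoxyflavone)
Conditions: H2 (1 atm), Pd/C (10%), EtOAc–MeOH, rt
Reagents that add atoms: none
Why: Catalytic hydrogenolysis of aryl benzyl ethers; methyl ethers, the chelated phenol and the C2=C3 bond of the flavone, which is part of a vinylogous ester, should not be reduced at atmospheric pressure if the reaction is stopped after two equivalents of hydrogen.

Compound list

1 | 3,4-bis(benzyloxy)benzaldehyde | O=Cc1ccc(OCc2ccccc2)c(OCc2ccccc2)c1 | starting material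
2 | (E)-1-methoxy-3-(trimethylsilyloxy)buta-1,3-diene | CO/C=C/C(=C)O[Si](C)(C)C | starting material
3 | 2-[3,4-bis(benzyloxy)phenyl]-6-methoxy-4-(trimethylsilyloxy)-3,6-dihydro-2H-pyran (racemic, mixture of diastereomers) | COC1C=C(O[Si](C)(C)C)CC(c2ccc(OCc3ccccc3)c(OCc3ccccc3)c2)O1 | intermediate
4 | rac-2-[3,4-bis(benzyloxy)phenyl]-2,3-dihydro-4H-pyran-4-one | O=C1C=COC(c2ccc(OCc3ccccc3)c(OCc3ccccc3)c2)C1 | intermediate
5 | rac-2-[3,4-bis(benzyloxy)phenyl]-5-iodo-2,3-dihydro-4H-pyran-4-one | O=C1CC(c2ccc(OCc3ccccc3)c(OCc3ccccc3)c2)OC=C1I | intermediate
6 | 2-[3,4-bis(benzyloxy)phenyl]-5-iodo-4H-pyran-4-one | O=c1cc(-c2ccc(OCc3ccccc3)c(OCc3ccccc3)c2)occ1I | intermediate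
7 | dimethyl squarate (3,4-dimethoxycyclobut-3-ene-1,2-dione) | COC1=C(OC)C(=O)C1=O | starting material
8 | {6-[3,4-bis(benzyloxy)phenyl]-4-oxo-4H-pyran-3-yl}magnesium chloride (as its LiCl complex) | O=c1cc(-c2ccc(OCc3ccccc3)c(OCc3ccccc3)c2)occ1[Mg]Cl | intermediate
9 | rac-4-{6-[3,4-bis(benzyloxy)phenyl]-4-oxo-4H-pyran-3-yl}-4-hydroxy-2,3-dimethoxycyclobut-2-en-1-one | COC1=C(OC)C(O)(c2coc(-c3ccc(OCc4ccccc4)c(OCc4ccccc4)c3)cc2=O)C1=O | intermediate
10 | (3Z)-4-{6-[3,4-bis(benzyloxy)phenyl]-4-oxo-4H-pyran-3-yl}-4-hydroxy-2,3-dimethoxybuta-1,3-dien-1-one (pyranonyl group cis to the ketene-bearing carbon) | O=C=C(OC)/C(OC)=C(/O)c1coc(-c2ccc(OCc3ccccc3)c(OCc3ccccc3)c2)cc1=O | intermediate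
11 | rac-2-[3,4-bis(benzyloxy)phenyl]-5-hydroxy-6,7-dimethoxy-8aH-chromene-4,8-dione | COC1=C(OC)C(=O)C2OC(c3ccc(OCc4ccccc4)c(OCc4ccccc4)c3)=CC(=O)C2=C1O | intermediate
12 | 3',4'-bis(benzyloxy)-5,8-dihydroxy-6,7-dimethoxyflavone | COc1c(OC)c(O)c2c(=O)cc(-c3ccc(OCc4ccccc4)c(OCc4ccccc4)c3)oc2c1O | intermediate
13 | 3',4'-bis(benzyloxy)-5-hydroxy-6,7,8-trimethoxyflavone | COc1c(OC)c(O)c2c(=O)cc(-c3ccc(OCc4ccccc4)c(OCc4ccccc4)c3)oc2c1OC | intermediate
14 | sideritiflavone (3',4',5-trihydroxy-6,7,8-trimethoxyflavone) | COc1c(OC)c(O)c2c(=O)cc(-c3ccc(O)c(O)c3)oc2c1OC | target

Total step count: 7. Longest linear sequence: 7 steps (1 to 14; 2 and 7 enter as single-step partners).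

Steps least certain to work

Step 5 (key step).
- What may go wrong: ring opening is reversible, so if the six-electron closure onto the partly delocalised pyranone double bond is slow, the material can drain away through inward rotation of the hydroxyl and its addition to the ketene (lactonisation). The hydroquinone product can also be oxidised by traces of air during heating or isolation.
- Fallback, from 9 back to 12: silylation (TMSCl, imidazole, CH2Cl2, 0 °C) would give 4-{6-[3,4-bis(benzyloxy)phenyl]-4-oxo-4H-pyran-3-yl}-2,3-dimethoxy-4-(trimethylsilyloxy)cyclobut-2-en-1-one F1. It has no free hydroxyl to trap the ketene and can therefore be heated harder (toluene or xylene). 4-Silyloxycyclobutenones are standard substrates of the same ring expansion, so thermolysis should give 3',4'-bis(benzyloxy)-8-hydroxy-6,7-dimethoxy-5-(trimethylsilyloxy)flavone F2. Dilute HCl in THF would remove the labile silyl ether next to the carbonyl and rejoin the route at 12.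

Step 4.
- What may go wrong: the magnesiated pyranone can undergo beta-elimination with ring opening, since the ring oxygen would leave as a stabilised diketone enolate. The exchange reagent can also add to the pyranone carbonyl or to C2, and the addition to 7 can be slow or occur twice.
- Fallback, from 5 back to 13: the coupling is moved to the dihydropyranone, whose ring oxygen is a much poorer leaving group. Exchange of 5 with iPrMgCl·LiCl at −78 °C and addition to 7 would give 4-{2-[3,4-bis(benzyloxy)phenyl]-4-oxo-3,4-dihydro-2H-pyran-5-yl}-4-hydroxy-2,3-dimethoxycyclobut-2-en-1-one F3. The exchange would have to outrun proton transfer from the enolisable CH2 of 5. Thermolysis in toluene, the ordinary 4-alkenyl case of the ring expansion, would give rac-3',4'-bis(benzyloxy)-5,8-dihydroxy-6,7-dimethoxyflavanone F4. TMSCHN2 in toluene–methanol would methylate only the unchelated C8 hydroxyl, without the base that could open the flavanone to a chalcone, giving rac-3',4'-bis(benzyloxy)-5-hydroxy-6,7,8-trimethoxyflavanone F5. Dehydrogenation with catalytic I2 in DMSO at 120 °C, the standard flavanone-to-flavone oxidation, rejoins the route at 13.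

Step 3.
- What may go wrong: the oxocarbenium ion formed by hydride abstraction can be captured by adventitious water, which cleaves ring C in the manner of an oxidative benzyl ether cleavage. Alternatively, hydride abstraction may be sluggish for the electron-poor iodo enone.
- Fallback, from 5 back to 6: a two-stage selenoxide route. Enolisation with LiN(SiMe3)2 in THF at −78 °C and trapping with PhSeCl would give 2-[3,4-bis(benzyloxy)phenyl]-5-iodo-3-(phenylselanyl)-2,3-dihydro-4H-pyran-4-one F6. Oxidation with H2O2 at 0 °C and syn-elimination of the selenoxide toward the only available hydrogen, that on C2, would give 6.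

Step 6.
- What may go wrong: a second alkylation at the chelated C5 hydroxyl if excess base or reagent is present, and aerial oxidation of the hydroquinone monoanion to the 5,8-quinone.
- Fallback, from 12 directly to 14: exhaustive methylation (Me2SO4, K2CO3, acetone, reflux, Ar) would give 3',4'-bis(benzyloxy)-5,6,7,8-tetramethoxyflavone F7, so no selectivity is asked of the alkylation. A quinone formed by accident can first be reduced back with aqueous Na2S2O4. BCl3 with pentamethylbenzene in CH2Cl2 at −78 to 0 °C would then cleave the two benzyl ethers and, through chelation to the C4 carbonyl, only the C5 methyl ether. This arrives at 14 and makes step 7 unnecessary.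

Further compounds

F1 | step 5 | 4-{6-[3,4-bis(benzyloxy)phenyl]-4-oxo-4H-pyran-3-yl}-2,3-dimethoxy-4-(trimethylsilyloxy)cyclobut-2-en-1-one (racemic) | COC1=C(OC)C(O[Si](C)(C)C)(c2coc(-c3ccc(OCc4ccccc4)c(OCc4ccccc4)c3)cc2=O)C1=O
F2 | step 5 | 3',4'-bis(benzyloxy)-8-hydroxy-6,7-dimethoxy-5-(trimethylsilyloxy)flavone | COc1c(OC)c(O[Si](C)(C)C)c2c(=O)cc(-c3ccc(OCc4ccccc4)c(OCc4ccccc4)c3)oc2c1O
F3 | step 4 | 4-{2-[3,4-bis(benzyloxy)phenyl]-4-oxo-3,4-dihydro-2H-pyran-5-yl}-4-hydroxy-2,3-dimethoxycyclobut-2-en-1-one (racemic, mixture of diastereomers) | COC1=C(OC)C(O)(C2=COC(c3ccc(OCc4ccccc4)c(OCc4ccccc4)c3)CC2=O)C1=O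
F4 | step 4 | rac-3',4'-bis(benzyloxy)-5,8-dihydroxy-6,7-dimethoxyflavanone | COc1c(OC)c(O)c2c(c1O)OC(c1ccc(OCc3ccccc3)c(OCc3ccccc3)c1)CC2=O
F5 | step 4 | rac-3',4'-bis(benzyloxy)-5-hydroxy-6,7,8-trimethoxyflavanone | COc1c(OC)c(O)c2c(c1OC)OC(c1ccc(OCc3ccccc3)c(OCc3ccccc3)c1)CC2=O
F6 | step 3 | 2-[3,4-bis(benzyloxy)phenyl]-5-iodo-3-(phenylselanyl)-2,3-dihydro-4H-pyran-4-one (racemic, mixture of diastereomers) | O=C1C(I)=COC(c2ccc(OCc3ccccc3)c(OCc3ccccc3)c2)C1[Se]c1ccccc1
F7 | step 6 | 3',4'-bis(benzyloxy)-5,6,7,8-tetramethoxyflavone | COc1c(OC)c(OC)c2c(=O)cc(-c3ccc(OCc4ccccc4)c(OCc4ccccc4)c3)oc2c1OC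
A1 | alternative 1 | luteolin | O=c1cc(-c2ccc(O)c(O)c2)oc2cc(O)cc(O)c12
A2 | alternative 1 | 6,8-dibromo-2-(2,2-diphenyl-1,3-benzodioxol-5-yl)-5,7-dihydroxychromen-4-one | O=c1cc(-c2ccc3c(c2)OC(c2ccccc2)(c2ccccc2)O3)oc2c(Br)c(O)c(Br)c(O)c12
A3 | alternative 1 | 2-(2,2-diphenyl-1,3-benzodioxol-5-yl)-5,7-dihydroxy-6,8-dimethoxychromen-4-one | COc1c(O)c(OC)c2oc(-c3ccc4c(c3)OC(c3ccccc3)(c3ccccc3)O4)cc(=O)c2c1O
A4 | alternative 2 | pentacarbonyl[{2-[3,4-bis(benzyloxy)phenyl]-3,4-dihydro-2H-pyran-6-yl}(methoxy)methylidene]chromium (racemic) | COC(=[Cr](=C=O)(=C=O)(=C=O)(=C=O)=C=O)C1=CCCC(c2ccc(OCc3ccccc3)c(OCc3ccccc3)c2)O1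
A5 | alternative 2 | dimethoxyethyne | COC#COC
A6 | alternative 2 | rac-3',4'-bis(benzyloxy)-5-hydroxy-6,7,8-trimethoxyflavan | COc1c(OC)c(OC)c(O)c2c1OC(c1ccc(OCc3ccccc3)c(OCc3ccccc3)c1)CC2
A7 | alternative 3 | methyl 4-{6-[3,4-bis(benzyloxy)phenyl]-4-oxo-4H-pyran-2-yl}-2,4-dimethoxy-3-oxobutanoate (mixture of stereoisomers) | COC(=O)C(OC)C(=O)C(OC)c1cc(=O)cc(-c2ccc(OCc3ccccc3)c(OCc3ccccc3)c2)o1
A8 | alternative 3 | 3',4'-bis(benzyloxy)-5,7-dihydroxy-6,8-dimethoxyflavone | COc1c(O)c(OC)c2oc(-c3ccc(OCc4ccccc4)c(OCc4ccccc4)c3)cc(=O)c2c1O
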